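**Assumption:** small reagents that deliver a few atoms (CO2, allyl bromide, paraformaldehyde, ethylene glycol, water) are named on the reagent line and not numbered; LDA and i‑PrMgCl·LiCl are bought as solutions; the ketoreductase is picked from a commercial engineered panel.

## Retrosynthetic overview

1. Target 18 ⇐ (S)‑carbinol 16 by Pd(0) removal of the allyl ester and allyl ether, then acetal hydrolysis.
2. The only stereocentre ⇐ prochiral aryl isobutyl ketone 15, reduced late by a ketoreductase (KRED, NADPH‑dependent alcohol dehydrogenase).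
3. Diaryl ether C–O bond ⇐ SNAr of salicylaldehyde‑type phenol 13 on aryl fluoride 8, whose fluorine is activated by the ortho ester and by the para ketone that the enzyme later reduces.
4. Ring A piece 8 ⇐ 2‑bromo‑5‑fluoroanisole (ortho‑lithiation/CO2, Br/Mg exchange + isovaleraldehyde, oxidation); ring B piece 13 ⇐ creosol (ortho‑formylation, demethylation, dianion mono‑allylation).
5. No carbocycle is built: both benzene rings are bought; the only ring formed is the temporary dioxolane (step 9), opened in the last step.

## Route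

Step 1
Reactants: 1 2-bromo-5-fluoroanisole
Product: 3 3-bromo-6-fluoro-2-methoxybenzoic acid, via aryllithium 2 (not isolated)
Conditions: LDA (1.1 equiv), THF, −78 °C, 1 h; CO2 (g), −78 °C → rt; 1 M HCl
Reagents that add atoms: carbon dioxide, O=C=O
Why: Directed ortho‑metalation removes the most acidic proton (flanked by F and OMe) while LDA at −78 °C leaves the C–Br bond alone, and the aryllithium is carboxylated by CO2.

Step 2
Reactants: 3 3-bromo-6-fluoro-2-methoxybenzoic acid
Product: 4 allyl 3-bromo-6-fluoro-2-methoxybenzoate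
Conditions: allyl bromide (1.2 equiv), K2CO3 (1.5 equiv), DMF, rt
Reagents that add atoms: allyl bromide, C=CCBr
Why: SN2 O‑alkylation of the carboxylate is insensitive to the two ortho substituents that block Fischer esterification, and the allyl ester can later be removed under neutral Pd(0) conditions.

Step 3
Reactants: 4 allyl 3-bromo-6-fluoro-2-methoxybenzoate; 5 3-methylbutanal (isovaleraldehyde)
Product: 7 racemic allyl 6-fluoro-3-(1-hydroxy-3-methylbutyl)-2-methoxybenzoate, via arylmagnesium chloride 6 (not isolated)
Conditions: i‑PrMgCl·LiCl (1.1 equiv), THF, −20 °C, 1 h; then 5 (1.3 equiv), −20 → 0 °C; aq. NH4Cl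
Reagents that add atoms: none
Why: Knochel Br/Mg exchange (turbo‑Grignard) is fast on this electron‑poor, OMe‑chelated bromide and tolerates the hindered ester at −20 °C, and Grignard 1,2‑addition to the aldehyde gives the carbinol, whose racemic centre is erased in step 4.

Step 4
Reactants: 7 racemic allyl 6-fluoro-3-(1-hydroxy-3-methylbutyl)-2-methoxybenzoate
Product: 8 allyl 6-fluoro-2-methoxy-3-(3-methylbutanoyl)benzoate
Conditions: Dess–Martin periodinane (1.2 equiv), CH2Cl2, rt
Reagents that add atoms: none
Why: Dess–Martin oxidation of a secondary benzylic alcohol is clean and neutral, and leaves the allyl ester and aryl fluoride untouched.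

Step 5
Reactants: 9 2-methoxy-4-methylphenol (creosol)
Product: 10 2-hydroxy-3-methoxy-5-methylbenzaldehyde
Conditions: MgCl2 (2 equiv), Et3N (4 equiv), (CH2O)n (6 equiv), MeCN, reflux; 1 M HCl
Reagents that add atoms: paraformaldehyde (formaldehyde), C=O
Why: Magnesium‑mediated ortho‑formylation (Casnati–Skattebøl) delivers formaldehyde within the Mg phenoxide chelate only to the free position ortho to OH, and a second formaldehyde oxidises the hydroxymethyl intermediate by hydride transfer.

Step 6
Reactants: 10 2-hydroxy-3-methoxy-5-methylbenzaldehyde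
Product: 11 2,3-dihydroxy-5-methylbenzaldehyde
Conditions: BBr3 (2.5 equiv), CH2Cl2, −78 °C → rt; H2O
Reagents that add atoms: none
Why: Lewis‑acid ether cleavage by BBr3 demethylates the aryl methyl ether (as for o‑vanillin) without harming the aldehyde at low temperature.

Step 7
Reactants: 11 2,3-dihydroxy-5-methylbenzaldehyde
Product: 13 3-(allyloxy)-2-hydroxy-5-methylbenzaldehyde, via disodium catecholate 12 (not isolated)
Conditions: NaH (2.2 equiv), DMSO, rt, 1 h; allyl bromide (1.0 equiv), rt; aq. HCl
Reagents that add atoms: allyl bromide, C=CCBr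
Why: In the dianion the 2‑oxide is delocalised into and chelated by the formyl group, so Williamson alkylation with one equivalent of allyl bromide occurs at the more nucleophilic 3‑oxide.

Step 8
Reactants: 8 allyl 6-fluoro-2-methoxy-3-(3-methylbutanoyl)benzoate; 13 3-(allyloxy)-2-hydroxy-5-methylbenzaldehyde
Product: 14 allyl 6-[2-(allyloxy)-6-formyl-4-methylphenoxy]-2-methoxy-3-(3-methylbutanoyl)benzoate
Conditions: Cs2CO3 (1.5 equiv), DMF, 70 °C
Reagents that add atoms: none
Why: SNAr: the fluoride is activated by the ortho ester and the para ketone (Meisenheimer stabilisation) and fluoride leaves far more readily than the methoxy group, so the caesium phenoxide of 13 gives the diaryl ether under mild carbonate conditions.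

Step 9
Reactants: 14 allyl 6-[2-(allyloxy)-6-formyl-4-methylphenoxy]-2-methoxy-3-(3-methylbutanoyl)benzoate
Product: 15 allyl 6-[2-(allyloxy)-6-(1,3-dioxolan-2-yl)-4-methylphenoxy]-2-methoxy-3-(3-methylbutanoyl)benzoate
Conditions: ethylene glycol (5 equiv), p‑TsOH·H2O (5 mol %), toluene, reflux, Dean–Stark
Reagents that add atoms: ethylene glycol, OCCO
Why: Chemoselective acetalisation protects the aldehyde, while the hindered, conjugated ortho‑methoxyaryl ketone does not ketalise; the mask is needed because ketoreductases also reduce aryl aldehydes.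

Step 10
Reactants: 15 allyl 6-[2-(allyloxy)-6-(1,3-dioxolan-2-yl)-4-methylphenoxy]-2-methoxy-3-(3-methylbutanoyl)benzoate
Product: 16 allyl 6-[2-(allyloxy)-6-(1,3-dioxolan-2-yl)-4-methylphenoxy]-3-[(1S)-1-hydroxy-3-methylbutyl]-2-methoxybenzoate
Conditions: (S)‑selective ketoreductase (KRED, engineered NADPH‑dependent alcohol dehydrogenase), NADP+ (cat.), i‑PrOH/phosphate buffer pH 7 (with 10 % DMSO), 30–35 °C
Reagents that add atoms: none
Why: Biocatalytic asymmetric ketone reduction: the enzyme binds the aryl group in its large pocket and the isobutyl group in the small one, and delivers the NADPH hydride to the Re face (Prelog sense) to give the (S)‑carbinol, with i‑PrOH recycling the cofactor.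

Step 11
Reactants: 16 allyl 6-[2-(allyloxy)-6-(1,3-dioxolan-2-yl)-4-methylphenoxy]-3-[(1S)-1-hydroxy-3-methylbutyl]-2-methoxybenzoate
Product: 17 6-[2-(1,3-dioxolan-2-yl)-6-hydroxy-4-methylphenoxy]-3-[(1S)-1-hydroxy-3-methylbutyl]-2-methoxybenzoic acid
Conditions: Pd(PPh3)4 (5 mol %), morpholine (10 equiv), THF, rt; NaH2PO4 buffer (pH 5) work‑up
Reagents that add atoms: none
Why: Tsuji–Trost deallylation: Pd(0) ionises both the allyl ester and the allyl aryl ether to π‑allyl complexes that morpholine traps, under neutral conditions that leave the carbinol stereocentre and the acetal untouched.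

Step 12
Reactants: 17 6-[2-(1,3-dioxolan-2-yl)-6-hydroxy-4-methylphenoxy]-3-[(1S)-1-hydroxy-3-methylbutyl]-2-methoxybenzoic acid
Product: 18 Tenellic acid B
Conditions: 0.5 M aq. HCl/THF (1:4), 0 °C → rt
Reagents that add atoms: water, O
Why: Acid‑catalysed acetal hydrolysis frees the aldehyde under conditions too mild to ionise the benzylic carbinol, whose cation is poorly stabilised (meta carboxyl, twisted flanked OMe), so the (S) centre is kept.

## Compound list

1 | 2-bromo-5-fluoroanisole (1-bromo-4-fluoro-2-methoxybenzene) | COc1cc(F)ccc1Br | starting material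
2 | (3-bromo-6-fluoro-2-methoxyphenyl)lithium | COc1c([Li])c(F)ccc1Br | intermediate (not isolated)
3 | 3-bromo-6-fluoro-2-methoxybenzoic acid | COc1c(C(=O)O)c(F)ccc1Br | intermediate
4 | allyl 3-bromo-6-fluoro-2-methoxybenzoate | COc1c(C(=O)OCC=C)c(F)ccc1Br | intermediate
5 | 3-methylbutanal (isovaleraldehyde) | CC(C)CC=O | starting material
6 | [3-(allyloxycarbonyl)-4-fluoro-2-methoxyphenyl]magnesium chloride | COc1c(C(=O)OCC=C)c(F)ccc1[Mg]Cl | intermediate (not isolated)
7 | racemic allyl 6-fluoro-3-(1-hydroxy-3-methylbutyl)-2-methoxybenzoate | COc1c(C(=O)OCC=C)c(F)ccc1C(O)CC(C)C | intermediate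
8 | allyl 6-fluoro-2-methoxy-3-(3-methylbutanoyl)benzoate | COc1c(C(=O)OCC=C)c(F)ccc1C(=O)CC(C)C | intermediate
9 | 2-methoxy-4-methylphenol (creosol) | COc1cc(C)ccc1O | starting material
10 | 2-hydroxy-3-methoxy-5-methylbenzaldehyde | COc1cc(C)cc(C=O)c1O | intermediate
11 | 2,3-dihydroxy-5-methylbenzaldehyde | Cc1cc(O)c(O)c(C=O)c1 | intermediate
12 | disodium 3-formyl-5-methylbenzene-1,2-diolate | Cc1cc([O-])c([O-])c(C=O)c1.[Na+].[Na+] | intermediate (not isolated)
13 | 3-(allyloxy)-2-hydroxy-5-methylbenzaldehyde | C=CCOc1cc(C)cc(C=O)c1O | intermediate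
14 | allyl 6-[2-(allyloxy)-6-formyl-4-methylphenoxy]-2-methoxy-3-(3-methylbutanoyl)benzoate | COc1c(C(=O)CC(C)C)ccc(Oc2c(OCC=C)cc(C)cc2C=O)c1C(=O)OCC=C | intermediate
15 | allyl 6-[2-(allyloxy)-6-(1,3-dioxolan-2-yl)-4-methylphenoxy]-2-methoxy-3-(3-methylbutanoyl)benzoate | COc1c(C(=O)CC(C)C)ccc(Oc2c(OCC=C)cc(C)cc2C3OCCO3)c1C(=O)OCC=C | intermediate
16 | allyl 6-[2-(allyloxy)-6-(1,3-dioxolan-2-yl)-4-methylphenoxy]-3-[(1S)-1-hydroxy-3-methylbutyl]-2-methoxybenzoate | COc1c([C@@H](O)CC(C)C)ccc(Oc2c(OCC=C)cc(C)cc2C3OCCO3)c1C(=O)OCC=C | intermediate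
17 | 6-[2-(1,3-dioxolan-2-yl)-6-hydroxy-4-methylphenoxy]-3-[(1S)-1-hydroxy-3-methylbutyl]-2-methoxybenzoic acid | COc1c([C@@H](O)CC(C)C)ccc(Oc2c(O)cc(C)cc2C3OCCO3)c1C(=O)O | intermediate
18 | Tenellic acid B, 6-(2-formyl-6-hydroxy-4-methylphenoxy)-3-[(1S)-1-hydroxy-3-methylbutyl]-2-methoxybenzoic acid | COc1c([C@@H](O)CC(C)C)ccc(Oc2c(O)cc(C)cc2C=O)c1C(=O)O | target

## Step count and risks

Total steps: 12. Longest linear sequence: 9 steps (1 → 3 → 4 → 7 → 8 → 14 → 15 → 16 → 17 → 18; steps 1–4 and 8–12). The ring B branch (steps 5–7) is 3 steps and joins at step 8.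

**Risk 1 – step 10 (enzymatic reduction).** Ketone 15 is large, lipophilic and flanked by an ortho methoxy group, with isobutyl as the "small" substituent, so panel screening may give low conversion or modest ee. The fallback sets out from 15 and comes back at 16 with no new compound (F0). It replaces the biocatalyst by Noyori–Ikariya asymmetric transfer hydrogenation with RuCl[(S,S)‑TsDPEN](p‑cymene) in HCO2H/Et3N (5:2)/EtOAc at 30 °C. The (S,S) catalyst gives the (S)‑carbinol through the CH/π‑controlled six‑membered transition state and tolerates the allyl groups, ester and acetal.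

**Risk 2 – step 8 (SNAr).** The phenoxide of 13 is doubly ortho‑substituted and is a weak nucleophile (vinylogous carboxylate), and the free aldehyde and the enolisable ketone meet under base. The fallback sets out from 13 and comes back at 15, skipping 14 and step 9. The aldehyde is masked first (ethylene glycol, cat. p‑TsOH, toluene, Dean–Stark) to give 2-(allyloxy)-6-(1,3-dioxolan-2-yl)-4-methylphenol F3. Its phenoxide is more electron‑rich and cannot take part in aldol or Cannizzaro chemistry. SNAr of F3 on 8 (Cs2CO3, DMSO, 60 °C) then gives 15 directly.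

**Risk 3 – step 3 (Br/Mg exchange beside an ester and an ortho‑fluoro ester).** The Grignard reagent could attack the allyl ester or displace the activated fluoride. The fallback sets out from 1 (with 5) and comes back at 7, bypassing 3 and 4 by doing the organometallic chemistry before the carboxyl group exists. Br/Mg exchange on 1 (i‑PrMgCl·LiCl, THF, 0 °C) and addition to 5 gives racemic 1-(4-fluoro-2-methoxyphenyl)-3-methylbutan-1-ol F1. LDA (2.2 equiv, THF, −78 °C) forms the alkoxide and then lithiates between F and OMe, and CO2 gives racemic 6-fluoro-3-(1-hydroxy-3-methylbutyl)-2-methoxybenzoic acid F2. Allyl bromide/KHCO3 in DMF alkylates only the carboxylate and gives 7.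

## Further compounds

F1 | step 3 | racemic 1-(4-fluoro-2-methoxyphenyl)-3-methylbutan-1-ol | COc1cc(F)ccc1C(O)CC(C)C
F2 | step 3 | racemic 6-fluoro-3-(1-hydroxy-3-methylbutyl)-2-methoxybenzoic acid | COc1c(C(=O)O)c(F)ccc1C(O)CC(C)C
F3 | step 8 | 2-(allyloxy)-6-(1,3-dioxolan-2-yl)-4-methylphenol | C=CCOc1cc(C)cc(C2OCCO2)c1O
F0 | step 10 | none | none
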